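The cyclohexane ring (ring B, C1'–C6'; C3' = CHBr, C4' = C(CH3)Cl) is cut at C1'–C6' and C2'–C3'. C4' is read as a ketone lying 1,4 to C1', with C3' as its α-carbon, so ring B becomes a 4-substituted cyclohex-2-enone. A one-pot amine-catalysed Michael addition/aldol condensation of an aldehyde with but-3-en-2-one forms both bonds and sets C1'. The aldehyde is a dioxolanone made from (R)-malic acid that already carries the quaternary carbinol C3 of the oxane (ring A) and its prenyl arm. The same acetal later templates the bromolactonisation that closes ring A, and the lactone carbonyl becomes the exocyclic enol ether.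

Key step: step 4

Remark on the chemistry: locants used below are ring A (oxane) O1, C2 (C=CH2), C3 (C–OH), C4, C5 (CHBr), C6 (CMe2), and ring B (cyclohexane) C1' (bonded to C3), C2', C3' (CHBr), C4' (C(CH3)Cl), C5', C6'. The target is taken as (3R,5R,1'S,3'S,4'S): in ring A bromine is cis to the hydroxyl, in ring B bromine is cis and chlorine trans to the C1' substituent. For compound 14 the C4' epimer with OH cis to Br is drawn; the other epimer would converge in step 9.

Step 1
Reactants: 1 (R)-malic acid; 2 pivalaldehyde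
Product: 3 2-[(2R,4R)-2-tert-butyl-5-oxo-1,3-dioxolan-4-yl]acetic acid
Conditions: TsOH·H2O (cat.), H2SO4 (cat.), pentane, reflux with water separator; crystallisation
Reagents that add atoms: none
Why: Acid-catalysed acetalisation of the α-hydroxy acid closes the five-membered acylal through the α-carboxyl group, and the cis isomer (tert-butyl cis to the CH2CO2H arm, new acetal centre R) should predominate and be purified by crystallisation.

Step 2
Reactants: 3 2-[(2R,4R)-2-tert-butyl-5-oxo-1,3-dioxolan-4-yl]acetic acid; 4 prenyl bromide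
Product: 5 2-[(2R,4R)-2-tert-butyl-4-(3-methylbut-2-en-1-yl)-5-oxo-1,3-dioxolan-4-yl]acetic acid
Conditions: LiN(SiMe3)2 (2.2 equiv), THF, −78 °C; then 4, −78 → −30 °C; aq. HCl work-up
Reagents that add atoms: none
Why: Dioxolanone enolate alkylation (self-regeneration of stereocentres): the carboxylate/enolate dianion should be alkylated anti to the tert-butyl group, so the prenyl group takes the place of the former hydrogen and the quaternary carbinol centre (future C3) is set with retention.

Step 3
Reactants: 5 2-[(2R,4R)-2-tert-butyl-4-(3-methylbut-2-en-1-yl)-5-oxo-1,3-dioxolan-4-yl]acetic acid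
Product: 7 2-[(2R,4R)-2-tert-butyl-4-(3-methylbut-2-en-1-yl)-5-oxo-1,3-dioxolan-4-yl]acetaldehyde, via acid chloride 6 (not isolated)
Conditions: (COCl)2, DMF (cat.), CH2Cl2, 0 °C → rt; evaporation; LiAlH(OtBu)3, THF, −78 °C
Reagents that add atoms: oxalyl chloride, ClC(=O)C(=O)Cl (chlorine of 6 only)
Why: Acid chloride formation followed by low-temperature reduction with the hindered alkoxyaluminium hydride should stop at the aldehyde and leave the hindered acylal carbonyl and both stereocentres untouched.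

Step 4
Reactants: 7 2-[(2R,4R)-2-tert-butyl-4-(3-methylbut-2-en-1-yl)-5-oxo-1,3-dioxolan-4-yl]acetaldehyde; 8 but-3-en-2-one
Product: 10 (4S)-4-[(2R,4R)-2-tert-butyl-4-(3-methylbut-2-en-1-yl)-5-oxo-1,3-dioxolan-4-yl]cyclohex-2-en-1-one, via keto-aldehyde 9 (not isolated)
Conditions: (R)-α,α-diphenylprolinol trimethylsilyl ether (20 mol %), ethyl 3,4-dihydroxybenzoate (20 mol %), CH2Cl2, 4 °C; then Bn2NH·CF3CO2H, toluene, 50 °C
Reagents that add atoms: none
Why: The secondary amine condenses with 7 to an (E)-enamine whose α-carbon (future C1') adds to the β-carbon of 8 (C6', activated by hydrogen bonding to the catechol), and hydrolysis gives 9; the ammonium salt then turns the methyl ketone into its enamine or enol, whose CH3 carbon (C3') adds to the aldehyde carbon (C2'), and dehydration gives the enone. The closest known reaction type is the organocatalytic Robinson-type annulation of aldehydes with methyl vinyl ketone to 4-substituted cyclohex-2-enones. Ring B closes in a 6-(enolendo)-exo-trig aldol mode followed by E1cB loss of water. C1' is set under catalyst control: the diarylsilyloxymethyl group shields one face of the enamine, and the (R)-catalyst should deliver C6' to the face that leads to (2R)-9 and (4S)-10, the remote (R)-carbinol centre being a spectator. The step needs C–C bond formation to outrun β-elimination of the acetal oxygen and epimerisation of 9, which the mildly acidic, low-temperature conditions and the quaternary β-carbon are meant to secure; the regiochemistry of the aldol is secured because only the methyl carbon of the ketone can close a six-membered ring.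

Step 5
Reactants: 10 (4S)-4-[(2R,4R)-2-tert-butyl-4-(3-methylbut-2-en-1-yl)-5-oxo-1,3-dioxolan-4-yl]cyclohex-2-en-1-one
Product: 12 (2R,4S)-2-hydroxy-4-[(2R,4R)-2-tert-butyl-4-(3-methylbut-2-en-1-yl)-5-oxo-1,3-dioxolan-4-yl]cyclohexan-1-one, via potassium enolate 11 (not isolated)
Conditions: KBH(s-Bu)3, THF, −78 °C; then 2-(phenylsulfonyl)-3-phenyloxaziridine, −78 °C; aq. work-up
Reagents that add atoms: 2-(phenylsulfonyl)-3-phenyloxaziridine, O=S(=O)(c1ccccc1)N1OC1c1ccccc1 (oxygen at C3'); KBH(s-Bu)3, CCC(C)[BH-](C(C)CC)C(C)CC.[K+] (potassium of 11 only)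
Why: Conjugate reduction of the β-unsubstituted enone by the bulky borohydride should give the C3'–C4' enolate regiospecifically, and Davis oxidation along the axial trajectory (chair-like transition state with the C1' substituent equatorial) should place the new C3'–OH trans to the C1' substituent.

Step 6
Reactants: 12 (2R,4S)-2-hydroxy-4-[(2R,4R)-2-tert-butyl-4-(3-methylbut-2-en-1-yl)-5-oxo-1,3-dioxolan-4-yl]cyclohexan-1-one
Product: 13 (2S,4S)-2-bromo-4-[(2R,4R)-2-tert-butyl-4-(3-methylbut-2-en-1-yl)-5-oxo-1,3-dioxolan-4-yl]cyclohexan-1-one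
Conditions: PPh3, CBr4, 2,6-lutidine, CH2Cl2, −20 → 0 °C
Reagents that add atoms: tetrabromomethane, BrC(Br)(Br)Br
Why: Appel reaction of the α-ketol: SN2 displacement of the oxyphosphonium group by bromide at the carbonyl-activated carbon should invert C3' and give the equatorial bromide cis to the C1' substituent.

Step 7
Reactants: 13 (2S,4S)-2-bromo-4-[(2R,4R)-2-tert-butyl-4-(3-methylbut-2-en-1-yl)-5-oxo-1,3-dioxolan-4-yl]cyclohexan-1-one
Product: 14 (1R,2S,4S)-2-bromo-1-methyl-4-[(2R,4R)-2-tert-butyl-4-(3-methylbut-2-en-1-yl)-5-oxo-1,3-dioxolan-4-yl]cyclohexan-1-ol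
Conditions: MeMgBr, CeCl3, THF, −78 °C; aq. work-up
Reagents that add atoms: methylmagnesium bromide, C[Mg]Br
Why: Cerium-mediated Grignard 1,2-addition to the α-bromo ketone, which is far more electrophilic than the hindered acylal, should give the tertiary bromohydrin, equatorial attack favouring OH cis to Br.

Step 8
Reactants: 14 (1R,2S,4S)-2-bromo-1-methyl-4-[(2R,4R)-2-tert-butyl-4-(3-methylbut-2-en-1-yl)-5-oxo-1,3-dioxolan-4-yl]cyclohexan-1-ol
Product: 16 (3R,5R)-5-bromo-3-[(1S,3S,4R)-3-bromo-4-hydroxy-4-methylcyclohexyl]-3-hydroxy-6,6-dimethyloxan-2-one, via hemiacetal 15 (not isolated)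
Conditions: NBS, (CF3)2CHOH/CH2Cl2, −20 → 0 °C; then H2O, NaHCO3
Reagents that add atoms: N-bromosuccinimide, O=C1CCC(=O)N1Br (bromine at C5); water, O (oxygen of the hemiacetal OH in 15 only)
Why: Proposed new method: NBS in (CF3)2CHOH should form the bromonium ion of the prenyl alkene, which is opened 6-endo at the tertiary carbon C6 by the carbonyl oxygen of the dioxolanone to close ring A; the dialkoxycarbenium ion then fragments at the acetal C–O bond to the δ-lactone and an oxocarbenium ion that water converts into hemiacetal 15 and on to the free C3–OH with loss of pivalaldehyde; because the five-membered acylal holds the C3–O bond anti to the attacking carbonyl oxygen, the chair transition state must place ring B axial and the C3 oxygen equatorial, and with bromine equatorial this sets C5 as R (Br cis to the C3–OH); the closest known reaction type is halolactonisation of alkenoic esters with loss of the ester O-substituent (tert-butyl or benzyl esters), together with the classical NBS bromolactonisation of 5-methylhex-4-enoic acids.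

Step 9
Reactants: 16 (3R,5R)-5-bromo-3-[(1S,3S,4R)-3-bromo-4-hydroxy-4-methylcyclohexyl]-3-hydroxy-6,6-dimethyloxan-2-one
Product: 17 (3R,5R)-5-bromo-3-[(1S,3S,4S)-3-bromo-4-chloro-4-methylcyclohexyl]-3-hydroxy-6,6-dimethyloxan-2-one
Conditions: HCl (4 M in 1,4-dioxane), CH2Cl2, 0 °C
Reagents that add atoms: hydrogen chloride, Cl
Why: SN1 substitution of the tertiary alcohol with neighbouring-group participation by the C3' bromine: chloride should open the bridged bromonium ion at the tertiary carbon C4' anti to bromine, so that either carbinol epimer gives Cl trans to Br (4'S), while the α-hydroxy lactone resists ionisation.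

Step 10
Reactants: 17 (3R,5R)-5-bromo-3-[(1S,3S,4S)-3-bromo-4-chloro-4-methylcyclohexyl]-3-hydroxy-6,6-dimethyloxan-2-one
Product: 18 (3R,5R)-5-bromo-3-[(1S,3S,4S)-3-bromo-4-chloro-4-methylcyclohexyl]-6,6-dimethyl-2-methylideneoxan-3-ol
Conditions: Cp2Ti(μ-CH2)(μ-Cl)AlMe2 (Tebbe reagent, 3 equiv), pyridine, THF/toluene, −40 °C → rt; aq. NaOH work-up, basic alumina
Reagents that add atoms: Tebbe reagent, C[Al-]1(C)C[Ti]([Cl+]1)(C1C=CC=C1)C1C=CC=C1 (the CH2 carbon)
Why: Tebbe methylenation of the lactone carbonyl ([2+2] addition of Cp2Ti=CH2 and cycloreversion) should give the exocyclic enol ether, which cannot migrate into the ring because C3 is quaternary, while the free tertiary hydroxyl only consumes excess reagent and no stereocentre is touched.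

Compound list
1 | (R)-malic acid | O[C@H](CC(=O)O)C(=O)O | starting material
2 | pivalaldehyde | CC(C)(C)C=O | starting material
3 | 2-[(2R,4R)-2-tert-butyl-5-oxo-1,3-dioxolan-4-yl]acetic acid | OC(=O)C[C@H]1O[C@@H](C(C)(C)C)OC1=O | intermediate
4 | prenyl bromide (1-bromo-3-methylbut-2-ene) | CC(C)=CCBr | starting material
5 | 2-[(2R,4R)-2-tert-butyl-4-(3-methylbut-2-en-1-yl)-5-oxo-1,3-dioxolan-4-yl]acetic acid | OC(=O)C[C@@]1(CC=C(C)C)O[C@@H](C(C)(C)C)OC1=O | intermediate
6 | 2-[(2R,4R)-2-tert-butyl-4-(3-methylbut-2-en-1-yl)-5-oxo-1,3-dioxolan-4-yl]acetyl chloride (not isolated) | ClC(=O)C[C@@]1(CC=C(C)C)O[C@@H](C(C)(C)C)OC1=O | intermediate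
7 | 2-[(2R,4R)-2-tert-butyl-4-(3-methylbut-2-en-1-yl)-5-oxo-1,3-dioxolan-4-yl]acetaldehyde | O=CC[C@@]1(CC=C(C)C)O[C@@H](C(C)(C)C)OC1=O | intermediate
8 | but-3-en-2-one (methyl vinyl ketone) | CC(=O)C=C | starting material
9 | (2R)-2-[(2R,4R)-2-tert-butyl-4-(3-methylbut-2-en-1-yl)-5-oxo-1,3-dioxolan-4-yl]-5-oxohexanal (not isolated) | CC(=O)CC[C@@H](C=O)[C@@]1(CC=C(C)C)O[C@@H](C(C)(C)C)OC1=O | intermediate
10 | (4S)-4-[(2R,4R)-2-tert-butyl-4-(3-methylbut-2-en-1-yl)-5-oxo-1,3-dioxolan-4-yl]cyclohex-2-en-1-one | CC(C)=CC[C@@]1(O[C@@H](C(C)(C)C)OC1=O)[C@H]2CCC(=O)C=C2 | intermediate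
11 | potassium enolate of the 2,3-dihydro ketone, C3'=C4' (not isolated) | CC(C)=CC[C@@]1(O[C@@H](C(C)(C)C)OC1=O)[C@H]2CCC([O-])=CC2.[K+] | intermediate
12 | (2R,4S)-2-hydroxy-4-[(2R,4R)-2-tert-butyl-4-(3-methylbut-2-en-1-yl)-5-oxo-1,3-dioxolan-4-yl]cyclohexan-1-one (OH trans to the side chain) | CC(C)=CC[C@@]1(O[C@@H](C(C)(C)C)OC1=O)[C@H]2CCC(=O)[C@H](O)C2 | intermediate
13 | (2S,4S)-2-bromo-4-[(2R,4R)-2-tert-butyl-4-(3-methylbut-2-en-1-yl)-5-oxo-1,3-dioxolan-4-yl]cyclohexan-1-one (Br cis to the side chain) | CC(C)=CC[C@@]1(O[C@@H](C(C)(C)C)OC1=O)[C@H]2CCC(=O)[C@@H](Br)C2 | intermediate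
14 | (1R,2S,4S)-2-bromo-1-methyl-4-[(2R,4R)-2-tert-butyl-4-(3-methylbut-2-en-1-yl)-5-oxo-1,3-dioxolan-4-yl]cyclohexan-1-ol | CC(C)=CC[C@@]1(O[C@@H](C(C)(C)C)OC1=O)[C@H]2CC[C@@](C)(O)[C@@H](Br)C2 | intermediate
15 | (3R,5R)-5-bromo-3-[(1S,3S,4R)-3-bromo-4-hydroxy-4-methylcyclohexyl]-3-(1-hydroxy-2,2-dimethylpropoxy)-6,6-dimethyloxan-2-one (not isolated) | O=C1OC(C)(C)[C@H](Br)C[C@@]1(OC(O)C(C)(C)C)[C@H]2CC[C@@](C)(O)[C@@H](Br)C2 | intermediate
16 | (3R,5R)-5-bromo-3-[(1S,3S,4R)-3-bromo-4-hydroxy-4-methylcyclohexyl]-3-hydroxy-6,6-dimethyloxan-2-one | O=C1OC(C)(C)[C@H](Br)C[C@@]1(O)[C@H]2CC[C@@](C)(O)[C@@H](Br)C2 | intermediate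
17 | (3R,5R)-5-bromo-3-[(1S,3S,4S)-3-bromo-4-chloro-4-methylcyclohexyl]-3-hydroxy-6,6-dimethyloxan-2-one | O=C1OC(C)(C)[C@H](Br)C[C@@]1(O)[C@H]2CC[C@](C)(Cl)[C@@H](Br)C2 | intermediate
18 | (3R,5R)-5-bromo-3-[(1S,3S,4S)-3-bromo-4-chloro-4-methylcyclohexyl]-6,6-dimethyl-2-methylideneoxan-3-ol | C=C1OC(C)(C)[C@H](Br)C[C@@]1(O)[C@H]1CC[C@](C)(Cl)[C@@H](Br)C1 | target

Total step count: 10. Longest linear sequence: 10 steps (from 1).

Steps most likely to fail

Step 8 (proposed new method). The weakly nucleophilic acylal carbonyl may fail to capture the bromonium ion, so that attack by the solvent or by the acetal ether oxygen (five-membered ring closure) takes over, or the acetal may be cleaved before cyclisation so that the template is lost. The fallback uses known chemistry and sets out from 14. The dioxolanone would be hydrolysed with LiOH/H2O2 in THF/H2O at 0 °C to (2R)-2-[(1S,3S,4R)-3-bromo-4-hydroxy-4-methylcyclohexyl]-2-hydroxy-5-methylhex-4-enoic acid F1. A classical bromolactonisation of the free carboxylate (NBS, NaHCO3, CH2Cl2/H2O, 0 °C; 6-endo closure at the tertiary carbon) would then lead back to 16. Without the template, facial control rests on the chair transition state alone, so 16 would have to be separated by chromatography from its C5 epimer, (3R,5S)-5-bromo-3-[(1S,3S,4R)-3-bromo-4-hydroxy-4-methylcyclohexyl]-3-hydroxy-6,6-dimethyloxan-2-one F2.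

Step 4 (key step). The enamine may expel the β-acetal oxygen (ring opening of the dioxolanone), the Michael addition at the neopentyl-type α-carbon may be too slow, or facial control by the catalyst may be eroded by the neighbouring quaternary centre. The fallback sets out from 7 and gives up amine catalysis. Silylation (Me3SiCl, NaI, Et3N, MeCN) would give the trimethylsilyl enol ether (2R,5R)-2-tert-butyl-5-(3-methylbut-2-en-1-yl)-5-[2-(trimethylsilyloxy)ethenyl]-1,3-dioxolan-4-one F3 (E/Z mixture). A Mukaiyama–Michael addition to 8 (BF3·OEt2, CH2Cl2, −78 °C) would then give 9 together with its epimer (2S)-2-[(2R,4R)-2-tert-butyl-4-(3-methylbut-2-en-1-yl)-5-oxo-1,3-dioxolan-4-yl]-5-oxohexanal F4. Cyclisation with Bn2NH·CF3CO2H as in step 4 would return to the route at 10 after chromatographic removal of the epimeric enone (4R)-4-[(2R,4R)-2-tert-butyl-4-(3-methylbut-2-en-1-yl)-5-oxo-1,3-dioxolan-4-yl]cyclohex-2-en-1-one F5.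

Step 9. The tertiary cation may be captured before the bromine bridges (loss of facial control at C4'), may lose a proton to give alkenes, or the bromonium ion may open at the secondary carbon (bromine migration); the acid may also ionise the tertiary alkyl–oxygen bond of the lactone. The fallback sets out from 14 and changes the order of events, so that no lactone and no free C3–OH meet the chlorination. The tertiary alcohol of 14 would be activated under neutral conditions with 1-chloro-N,N,2-trimethylprop-1-en-1-amine (CH2Cl2, 0 °C), which tolerates the prenyl group, to give (2R,5R)-5-[(1S,3S,4S)-3-bromo-4-chloro-4-methylcyclohexyl]-2-tert-butyl-5-(3-methylbut-2-en-1-yl)-1,3-dioxolan-4-one F6. The conditions of step 8 would then close ring A through the hemiacetal (3R,5R)-5-bromo-3-[(1S,3S,4S)-3-bromo-4-chloro-4-methylcyclohexyl]-3-(1-hydroxy-2,2-dimethylpropoxy)-6,6-dimethyloxan-2-one F7 (not isolated) and come back to the route at 17.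

Further compounds
F1 | step 8 | (2R)-2-[(1S,3S,4R)-3-bromo-4-hydroxy-4-methylcyclohexyl]-2-hydroxy-5-methylhex-4-enoic acid | CC(C)=CC[C@](O)(C(=O)O)[C@H]1CC[C@@](C)(O)[C@@H](Br)C1
F2 | step 8 | (3R,5S)-5-bromo-3-[(1S,3S,4R)-3-bromo-4-hydroxy-4-methylcyclohexyl]-3-hydroxy-6,6-dimethyloxan-2-one | O=C1OC(C)(C)[C@@H](Br)C[C@@]1(O)[C@H]2CC[C@@](C)(O)[C@@H](Br)C2
F3 | step 4 | (2R,5R)-2-tert-butyl-5-(3-methylbut-2-en-1-yl)-5-[2-(trimethylsilyloxy)ethenyl]-1,3-dioxolan-4-one (E/Z mixture) | C[Si](C)(C)OC=C[C@@]1(CC=C(C)C)O[C@@H](C(C)(C)C)OC1=O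
F4 | step 4 | (2S)-2-[(2R,4R)-2-tert-butyl-4-(3-methylbut-2-en-1-yl)-5-oxo-1,3-dioxolan-4-yl]-5-oxohexanal | CC(=O)CC[C@H](C=O)[C@@]1(CC=C(C)C)O[C@@H](C(C)(C)C)OC1=O
F5 | step 4 | (4R)-4-[(2R,4R)-2-tert-butyl-4-(3-methylbut-2-en-1-yl)-5-oxo-1,3-dioxolan-4-yl]cyclohex-2-en-1-one | CC(C)=CC[C@@]1(O[C@@H](C(C)(C)C)OC1=O)[C@@H]2CCC(=O)C=C2
F6 | step 9 | (2R,5R)-5-[(1S,3S,4S)-3-bromo-4-chloro-4-methylcyclohexyl]-2-tert-butyl-5-(3-methylbut-2-en-1-yl)-1,3-dioxolan-4-one | CC(C)=CC[C@@]1(O[C@@H](C(C)(C)C)OC1=O)[C@H]2CC[C@](C)(Cl)[C@@H](Br)C2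
F7 | step 9 | (3R,5R)-5-bromo-3-[(1S,3S,4S)-3-bromo-4-chloro-4-methylcyclohexyl]-3-(1-hydroxy-2,2-dimethylpropoxy)-6,6-dimethyloxan-2-one | O=C1OC(C)(C)[C@H](Br)C[C@@]1(OC(O)C(C)(C)C)[C@H]2CC[C@](C)(Cl)[C@@H](Br)C2
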